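**Retrosynthetic overview**

1. Numbering used here: ring B (cyclohexene) C1(=C15)–C2(OH)–C3(OH)–C4(CH3)–C16; ring C (cyclopentane) C4–C5–C6–C7–C16; ring A (eleven-membered) C1, C15, C16, C7, C8(=C19H2), C9(OAc), C10, C11, C12(CH3), C13, C14.
2. Ring A is closed last, at C14–C1, by hydroboration of a terminal C13=C14 vinyl group and intramolecular B-alkyl Suzuki–Miyaura coupling with a C1 vinyl iodide. The enabling feature is the C1=C15 double bond of ring B next to C2: with C2 as a ketone, C1 is the α-carbon of a 3-methylcyclohex-2-enone and can be iodinated, while C3 is carried as a dimethyl ketal.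
3. The C9–C14 chain is joined at C8–C9 by an asymmetric Nozaki–Hiyama–Kishi reaction between a C8 enol triflate on ring C and a chiral-pool C7 aldehyde.
4. Rings B and C: oxidative dearomatization of a 2-methoxyphenol (ring B with both methyl groups and both oxygens in place), Diels–Alder reaction with isoprene, Cope rearrangement to a cis-octalenone, then ozonolysis/aldol ring contraction of the isoprene-derived ring to ring C and hydrogenation to set C7.
5. Ring order: B (from the arene), C, A; after ring A the C2 ketone is reduced, the C3 ketal is hydrolysed and the C3 ketone is reduced under direction of the 2-hydroxyl to give the trans-diol.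

Key step: step 13

Assumption: compounds 7–14 are racemic (each SMILES shows the enantiomer that is carried forward); the antipodal series is removed as a diastereomer after the ligand-controlled union with the enantiopure aldehyde in step 10.

**Route**

Step 1
Reactants: 1 2,4-dimethylanisole
Product: 4 2-methoxy-3,5-dimethylphenol, via aryllithium 2 (not isolated), via arylboronate 3 (not isolated)
Conditions: n-BuLi, TMEDA, Et2O, 0 °C to rt; B(OMe)3, −78 °C to rt; AcOH, 30% aq. H2O2, 0 °C to rt
Reagents that add atoms: hydrogen peroxide, OO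
Why: Directed ortho-lithiation at the only free position ortho to the methoxy group, borylation and oxidation of the aryl boronate should give the phenol (ortho-metalation/borylation/oxidation).

Step 2
Reactants: 4 2-methoxy-3,5-dimethylphenol; 5 isoprene
Product: 7 rac-3,3-dimethoxy-4,6-dimethyl-7-endo-(prop-1-en-2-yl)bicyclo[2.2.2]oct-5-en-2-one, via masked o-benzoquinone 6 (not isolated)
Conditions: PhI(OAc)2, MeOH, isoprene (20 equiv), 0 °C to 50 °C, sealed tube
Reagents that add atoms: methanol, CO
Why: Oxidative dearomatization should give the cyclohexa-2,4-dienone ketal 6, which reacts as the diene with the less substituted double bond of isoprene (Diels–Alder reaction of a masked o-benzoquinone, bonds C1–C6 and C4–C5), the ortho/endo preference of this diene placing the isopropenyl-bearing carbon next to the bridgehead α to the ketone and syn to the C15=C16 bridge, which fixes the relative configuration of C1, C4 and C6.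

Step 3
Reactants: 7 rac-bicyclo[2.2.2]octenone
Product: 8 rac-cis-1,1-dimethoxy-4,6,8a-trimethyl-4a,5,8,8a-tetrahydronaphthalen-2(1H)-one
Conditions: mesitylene, 200 °C, sealed tube
Reagents that add atoms: none
Why: Cope rearrangement of the endo 1,5-diene through the boat-like transition state enforced by the bicycle should break C1–C6, form C7–C16, restore the conjugated C1=C15 enone and give only the cis ring fusion (H-16 and the C4 methyl on one face).

Step 4
Reactants: 8 rac-cis-octalenone
Product: 10 rac-cis-2-[2,2-dimethoxy-1,5-dimethyl-3-oxo-6-(2-oxopropyl)cyclohex-4-en-1-yl]acetaldehyde, via ozonide 9 (not isolated)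
Conditions: O3, CH2Cl2, −78 °C (Sudan Red 7B as end-point indicator); Me2S, −78 °C to rt
Reagents that add atoms: ozone, [O-][O+]=O
Why: Ozone should attack the electron-rich trisubstituted C6=C8 alkene much faster than the enone double bond, and reductive work-up gives the methyl ketone (C8) and the aldehyde (C6) (chemoselective ozonolysis).

Step 5
Reactants: 10 rac keto aldehyde
Product: 11 rac-cis-3-acetyl-7,7-dimethoxy-4,7a-dimethyl-1,3a,7,7a-tetrahydro-6H-inden-6-one
Conditions: piperidine, AcOH, benzene, 80 °C
Reagents that add atoms: none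
Why: Intramolecular aldol condensation of the ketone α-carbon C7 onto the aldehyde carbon C6 should close ring C as the 1-acetylcyclopentene, because the alternative nucleophile C5 is a neopentyl carbon and the methyl group C19 would give a seven-membered ring.

Step 6
Reactants: 11 rac acetylcyclopentene
Product: 12 rac-3-acetyl-7,7-dimethoxy-4,7a-dimethyl-1,2,3,3a,7,7a-hexahydro-6H-inden-6-one (H-3, H-3a and 7a-CH3 all cis)
Conditions: H2 (1 atm), Pd/C, EtOAc, rt, stopped after 1 equiv of H2
Reagents that add atoms: none
Why: Syn-hydrogenation of the less hindered acetylcyclopentene double bond from the convex face of the cis-hydrindane (the face of H-16 and the C4 methyl) should set C7 with the acetyl group on the concave face, while the β,β-disubstituted cyclohexenone flanked by the ketal reacts more slowly (chemoselective heterogeneous hydrogenation).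

Step 7
Reactants: 12 rac methyl ketone
Product: 14 rac-1-(7,7-dimethoxy-4,7a-dimethyl-6-oxo-2,3,3a,6,7,7a-hexahydro-1H-inden-3-yl)ethenyl trifluoromethanesulfonate, via potassium enolate 13 (not isolated)
Conditions: KN(SiMe3)2, THF, −78 °C; PhNTf2, −78 to 0 °C
Reagents that add atoms: N-phenylbis(trifluoromethanesulfonimide), O=S(=O)(N(c1ccccc1)S(=O)(=O)C(F)(F)F)C(F)(F)F
Why: Kinetic deprotonation of the methyl group (the enone has no α′-hydrogen because C3 is a ketal) and O-sulfonylation should give the 1,1-disubstituted alkenyl triflate without touching C7 (kinetic enolate triflation).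

Step 8
Reactants: 15 (S)-β-citronellene
Product: 16 2,2-dimethyl-3-[(3S)-3-methylpent-4-en-1-yl]oxirane
Conditions: mCPBA (1.0 equiv), CH2Cl2, 0 °C
Reagents that add atoms: meta-chloroperoxybenzoic acid, OOC(=O)c1cccc(Cl)c1
Why: The trisubstituted alkene should be epoxidized much faster than the monosubstituted one (Prilezhaev epoxidation).

Step 9
Reactants: 16 epoxide
Product: 18 (4S)-4-methylhex-5-enal, via diol 17 (not isolated)
Conditions: H5IO6, THF/H2O, 0 °C to rt
Reagents that add atoms: none
Why: Acidic opening of the epoxide and periodate cleavage of the resulting glycol should give the aldehyde and acetone without touching the vinyl group or the stereocenter (glycol cleavage).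

Step 10
Reactants: 14 rac enol triflate; 18 (4S)-4-methylhex-5-enal
Product: 19 3-[(3R,6S)-3-hydroxy-6-methylocta-1,7-dien-2-yl]-7,7-dimethoxy-4,7a-dimethyl-1,2,3,3a,7,7a-hexahydro-6H-inden-6-one (ring configuration as in the target)
Conditions: CrCl2 (4 equiv), NiCl2 (2 mol %), chiral 2-(2-sulfonamidophenyl)oxazoline ligand (the enantiomer that leads to the (9R) alcohol), Et3N, THF/MeCN, rt; chromatographic removal of the diastereomer formed from ent-14
Reagents that add atoms: none
Why: Nozaki–Hiyama–Kishi addition (oxidative addition of the triflate at zerovalent nickel, transmetalation to trivalent chromium, addition to the aldehyde) should form C8–C9 and the C8=C19 methylene group, the ligand on chromium controlling C9, and because 18 is enantiopure the product from ent-14 is a separable diastereomer, so that the series is a single enantiomer from here on.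

Step 11
Reactants: 19 allylic alcohol
Product: 20 (3R,6S)-2-(7,7-dimethoxy-4,7a-dimethyl-6-oxo-2,3,3a,6,7,7a-hexahydro-1H-inden-3-yl)-6-methylocta-1,7-dien-3-yl acetate
Conditions: Ac2O, DMAP, pyridine, CH2Cl2, 0 °C to rt
Reagents that add atoms: acetic anhydride, CC(=O)OC(C)=O
Why: Nucleophile-catalysed acylation should install the C9 acetate of the target, which is compatible with all later steps.

Step 12
Reactants: 20 enone acetate
Product: 21 5-iodo derivative of 20 (iodine on C1 of the target numbering)
Conditions: I2, pyridine, CH2Cl2, 0 °C to rt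
Reagents that add atoms: iodine, II
Why: α-Iodination of the enone (conjugate addition of pyridine, iodination of the enolate, elimination) should place iodine on C1, the α-carbon of the 3-methylcyclohexenone, while the isolated alkenes add iodine only reversibly.

Step 13
Reactants: 21 α-iodoenone
Product: 23 tricyclic enone (target skeleton with C2 ketone and C3 dimethyl ketal), via alkylborane 22 (not isolated)
Conditions: 9-BBN-H dimer (1.2 equiv B–H), THF, 0 °C to rt; then addition over 8 h to Pd(dppf)Cl2 (20 mol %), Ph3As, Cs2CO3, DMF/THF/H2O, rt (final concentration 2 mM)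
Reagents that add atoms: none
Why: 9-BBN-H should add anti-Markovnikov to the monosubstituted C13=C14 alkene, and the B-alkyl-9-BBN, activated as its borate by the aqueous base, transmetalates to the alkenyl divalent-palladium iodide formed by oxidative addition of zerovalent palladium into the C1–I bond; reductive elimination from the twelve-membered alkyl(alkenyl)palladacycle then forms C14–C1. The closest known reaction type is the B-alkyl Suzuki–Miyaura coupling of 2-iodocycloalk-2-enones, which has also been used to close macrocycles. The eleven-membered ring A is closed in the endo mode with respect to the C1=C15 bond (both alkene carbons lie in the new ring), so the step creates the bridgehead tetrasubstituted alkene, which is E within ring A and Z within ring B, and completes the bicyclo[8.3.1] core. No stereocenter is formed; the alkene geometry is fixed by the cyclohexenone, and the chain can reach C1 because C7 carries C8 on the concave face, next to C15. The step needs chemoselective hydroboration, which the steric difference between the vinyl group and the C8=C19 alkene (flanked by C7 and the acetoxy-bearing C9) and the hindered position of the C2 ketone between the ketal carbon and C1–I should secure. It also needs cyclization to outrun oligomerization and ionization of the allylic acetate, which slow addition at high dilution and the fast oxidative addition into C1–I should secure.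

Step 14
Reactants: 23 tricyclic enone
Product: 24 C2 allylic alcohol (C3 dimethyl ketal)
Conditions: NaBH4, CeCl3·7H2O, MeOH, −78 °C
Reagents that add atoms: none
Why: Luche 1,2-reduction should deliver hydride to C2 from the face opposite the ansa chain of ring A (the convex face carrying H-16 and the C4 methyl), which places the 2-hydroxyl on the face of ring C and leaves the acetate untouched.

Step 15
Reactants: 24 allylic alcohol
Product: 25 C3 ketone with free 2-hydroxyl
Conditions: PPTS, acetone/H2O (10:1), 40 °C
Reagents that add atoms: water, O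
Why: Mild acid-catalysed ketal hydrolysis should unveil the C3 ketone without ionizing the allylic alcohol or cleaving the acetate.

Step 16
Reactants: 25 α-hydroxy ketone
Product: 26 target
Conditions: Me4NBH(OAc)3, MeCN/AcOH (1:1), −20 °C
Reagents that add atoms: none
Why: In this hydroxyl-directed triacetoxyborohydride reduction the 2-hydroxyl binds boron and delivers hydride to C3 on its own face, so the new 3-hydroxyl should be trans to the 2-hydroxyl and cis to the C4 methyl.

**Compound list**

1 | 2,4-dimethylanisole | COc1ccc(C)cc1C | starting material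
2 | (2-methoxy-3,5-dimethylphenyl)lithium | [Li]c1cc(C)cc(C)c1OC | intermediate
3 | dimethyl (2-methoxy-3,5-dimethylphenyl)boronate | COB(OC)c1cc(C)cc(C)c1OC | intermediate
4 | 2-methoxy-3,5-dimethylphenol | COc1c(O)cc(C)cc1C | intermediate
5 | isoprene (2-methylbuta-1,3-diene) | C=CC(C)=C | starting material
6 | 6,6-dimethoxy-3,5-dimethylcyclohexa-2,4-dien-1-one (masked o-benzoquinone) | O=C1C=C(C)C=C(C)C1(OC)OC | intermediate
7 | rac-3,3-dimethoxy-4,6-dimethyl-7-endo-(prop-1-en-2-yl)bicyclo[2.2.2]oct-5-en-2-one | C=C(C)[C@H]1C[C@@]2(C)C=C(C)[C@@H]1C(=O)C2(OC)OC | intermediate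
8 | rac-cis-1,1-dimethoxy-4,6,8a-trimethyl-4a,5,8,8a-tetrahydronaphthalen-2(1H)-one | CC1=CC[C@@]2(C)[C@@H](C1)C(C)=CC(=O)C2(OC)OC | intermediate
9 | secondary ozonide (1,2,4-trioxolane) of the C6=C7 bond of 8 | CC12C[C@H]3C(C)=CC(=O)C(OC)(OC)[C@@]3(C)CC(OO1)O2 | intermediate
10 | rac-cis-2-[2,2-dimethoxy-1,5-dimethyl-3-oxo-6-(2-oxopropyl)cyclohex-4-en-1-yl]acetaldehyde | O=CC[C@@]1(C)[C@@H](CC(C)=O)C(C)=CC(=O)C1(OC)OC | intermediate
11 | rac-cis-3-acetyl-7,7-dimethoxy-4,7a-dimethyl-1,3a,7,7a-tetrahydro-6H-inden-6-one | CC(=O)C1=CC[C@@]2(C)[C@@H]1C(C)=CC(=O)C2(OC)OC | intermediate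
12 | rac-3-acetyl-7,7-dimethoxy-4,7a-dimethyl-1,2,3,3a,7,7a-hexahydro-6H-inden-6-one (H-3, H-3a, 7a-CH3 all cis) | CC(=O)[C@@H]1CC[C@@]2(C)[C@@H]1C(C)=CC(=O)C2(OC)OC | intermediate
13 | potassium enolate of 12 (methyl side) | [K+].C=C([O-])[C@@H]1CC[C@@]2(C)[C@@H]1C(C)=CC(=O)C2(OC)OC | intermediate
14 | rac-1-(7,7-dimethoxy-4,7a-dimethyl-6-oxo-2,3,3a,6,7,7a-hexahydro-1H-inden-3-yl)ethenyl trifluoromethanesulfonate | C=C(OS(=O)(=O)C(F)(F)F)[C@@H]1CC[C@@]2(C)[C@@H]1C(C)=CC(=O)C2(OC)OC | intermediate
15 | (S)-β-citronellene, (3S)-3,7-dimethylocta-1,6-diene | CC(C)=CCC[C@H](C)C=C | starting material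
16 | 2,2-dimethyl-3-[(3S)-3-methylpent-4-en-1-yl]oxirane (both oxirane epimers) | CC1(C)OC1CC[C@H](C)C=C | intermediate
17 | (6S)-2,6-dimethyloct-7-ene-2,3-diol | CC(C)(O)C(O)CC[C@H](C)C=C | intermediate
18 | (4S)-4-methylhex-5-enal | O=CCC[C@H](C)C=C | intermediate
19 | 3-[(3R,6S)-3-hydroxy-6-methylocta-1,7-dien-2-yl]-7,7-dimethoxy-4,7a-dimethyl-1,2,3,3a,7,7a-hexahydro-6H-inden-6-one (H-3, H-3a, 7a-CH3 cis; single enantiomer) | C=C[C@@H](C)CC[C@@H](O)C(=C)[C@@H]1CC[C@@]2(C)[C@@H]1C(C)=CC(=O)C2(OC)OC | intermediate
20 | acetate of 19 | C=C[C@@H](C)CC[C@@H](OC(C)=O)C(=C)[C@@H]1CC[C@@]2(C)[C@@H]1C(C)=CC(=O)C2(OC)OC | intermediate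
21 | 5-iodo derivative of 20 (α-iodoenone) | C=C[C@@H](C)CC[C@@H](OC(C)=O)C(=C)[C@@H]1CC[C@@]2(C)[C@@H]1C(C)=C(I)C(=O)C2(OC)OC | intermediate
22 | B-alkyl-9-borabicyclo[3.3.1]nonane from hydroboration of the vinyl group of 21 | C(C[C@@H](C)CC[C@@H](OC(C)=O)C(=C)[C@@H]1CC[C@@]2(C)[C@@H]1C(C)=C(I)C(=O)C2(OC)OC)B3C4CCCC3CCC4 | intermediate
23 | tricyclic enone: target skeleton with C2 ketone and C3 dimethyl ketal | C=C1[C@H](OC(C)=O)CC[C@H](C)CCC2=C(C)[C@@H]3[C@H]1CC[C@]3(C)C(OC)(OC)C2=O | intermediate
24 | C2 alcohol with C3 dimethyl ketal | C=C1[C@H](OC(C)=O)CC[C@H](C)CCC2=C(C)[C@@H]3[C@H]1CC[C@]3(C)C(OC)(OC)[C@@H]2O | intermediate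
25 | C3 ketone with 2-hydroxyl | C=C1[C@H](OC(C)=O)CC[C@H](C)CCC2=C(C)[C@@H]3[C@H]1CC[C@]3(C)C(=O)[C@@H]2O | intermediate
26 | target (CNP0192310.3) | C=C1[C@H](OC(C)=O)CC[C@H](C)CCC2=C(C)[C@@H]3[C@H]1CC[C@]3(C)[C@@H](O)[C@@H]2O | target

**Step count and risks**

Total steps: 16. Longest linear sequence: 14 (steps 1–7 and 10–16).

Steps most likely to fail:

1. Step 13. Intermolecular coupling may outrun ring closure, or the borane may be lost to 1,2-reduction of the C2 ketone or to hydroboration of the C8=C19 alkene before the coupling. Fallback, from 20 back to 23: hydroboration with 9-BBN-H and oxidation with NaBO3·4H2O give the primary C14 alcohol F1; I2, PPh3 and imidazole give the primary iodide F2; I2/pyridine gives the iodoenone alkyl iodide F3. A nickel-catalysed reductive cross-electrophile coupling (NiI2, 4,4′-di-tert-butyl-2,2′-bipyridine, Mn powder, DMA, slow addition) then forms the same C14–C1 bond without an organoboron intermediate and delivers 23.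

2. Step 2. The masked o-benzoquinone may dimerize, isoprene may react through its 1,1-disubstituted double bond, or endo selectivity may be lost; each gives material that cannot undergo the Cope rearrangement to 8. Fallback, from 4 back to 7: 6 is generated in the presence of methyl vinyl ketone, an activated dienophile with a single C=C, to give the endo acetyl adduct F4. Wittig methylenation of its unhindered methyl ketone (Ph3P=CH2, THF, 0 °C) then gives 7.

3. Step 14. Facial selectivity of hydride addition to the C2 ketone may be poor or reversed. Fallback, from 23 back to 24: the C2-epimeric alcohol F5 is inverted by a Mitsunobu reaction with chloroacetic acid (PPh3, DIAD) to the chloroacetate F6. Thiourea/NaHCO3 in EtOH then removes the chloroacetyl group in the presence of the C9 acetate and gives 24.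

Further compounds
F1 | step 13 | primary C14 alcohol from hydroboration–oxidation of 20 | OCC[C@@H](C)CC[C@@H](OC(C)=O)C(=C)[C@@H]1CC[C@@]2(C)[C@@H]1C(C)=CC(=O)C2(OC)OC
F2 | step 13 | primary C14 iodide | ICC[C@@H](C)CC[C@@H](OC(C)=O)C(=C)[C@@H]1CC[C@@]2(C)[C@@H]1C(C)=CC(=O)C2(OC)OC
F3 | step 13 | iodoenone alkyl iodide | ICC[C@@H](C)CC[C@@H](OC(C)=O)C(=C)[C@@H]1CC[C@@]2(C)[C@@H]1C(C)=C(I)C(=O)C2(OC)OC
F4 | step 2 | rac-7-endo-acetyl-3,3-dimethoxy-4,6-dimethylbicyclo[2.2.2]oct-5-en-2-one | CC(=O)[C@H]1C[C@@]2(C)C=C(C)[C@@H]1C(=O)C2(OC)OC
F5 | step 14 | C2 epimer of 24 | C=C1[C@H](OC(C)=O)CC[C@H](C)CCC2=C(C)[C@@H]3[C@H]1CC[C@]3(C)C(OC)(OC)[C@H]2O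
F6 | step 14 | chloroacetate of 24 | C=C1[C@H](OC(C)=O)CC[C@H](C)CCC2=C(C)[C@@H]3[C@H]1CC[C@]3(C)C(OC)(OC)[C@@H]2OC(=O)CCl
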